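**Remark.** The configuration is read from the SMILES as (3R,5R,6S,3'R,5'S,6'S), with the C5 hydroxyl of ring A exo (on the side of the oxygen bridge). Carotenoid numbering (C1–C6 ring A, C1'–C6' ring B) is used for positions. Compounds 24 and 43 are taken as commercial.

## Analysis of the target

Target 48 is a C40 carotenoid, (3R,5R,6S,3'R,5'S,6'S)-3,6-epoxy-5,6,5',6'-tetrahydro-β,β-carotene-5,3',5',6'-tetrol. An all-E nonaene chain (C7 to C7', four methyl branches) links two different saturated end groups. Ring A is a 7-oxabicyclo[2.2.1]heptane: the oxygen bridges C3 and C6 (so the two bridgeheads are cis by necessity), C6 carries the chain and lies between the quaternary C1 (gem-dimethyl) and C5, and the C5 hydroxyl is exo. Ring B is a cyclohexane with a secondary 3'-hydroxyl and a trans 5',6'-diol of two tertiary alcohols; the 3'-OH is cis to the 6'-OH and trans to the 5'-OH. C3 and C6 have the same sense in both rings, but the two clusters of three stereocentres are separated by an achiral chain of eighteen sp2 carbons, so each half has to be made enantiopure on its own. Sensitive points are the polyene (light, oxygen, acid), the two C6–O bonds (tertiary and allylic once the chain is attached), and a β-hydroxy aldehyde stage in ring A whose alkoxide could open the strained bicycle by retro-aldol cleavage. The hard part is ring A: a fully substituted bridgehead between two fully substituted carbons, with an exo C5 hydroxyl that the usual anti opening of a 5,6-epoxide cannot deliver. The strategy rests on the two-carbon bridge C1–C2 of ring A. A furan and a 1,1-dimethyl oxyallyl cation assemble the same bicycle in one step but with a three-carbon bridge C1–C(=O)–C2, so the carbonyl carbon has to be excised.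

## Retrosynthetic reasoning

**48 from 47.** Only two silyl ethers are removed, at O3' and O5. Fluoride is the mildest reagent the finished polyene can meet, and nothing else has to be adjusted at the end.

**47 from 28 and 45 (C11=C12).** The chain is cut at a disubstituted double bond next to a methyl-bearing carbon. The Z isomer of such a bond is strained and relaxes to E on heating, so geometry is not a lasting problem. The cut gives a C15 ylide half with ring A (28) and a C25 aldehyde with ring B (45); all six stereocentres are then made on small fragments.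

**45 from 42 and 43 (C11'=C12').** The same kind of bond is cut on the other side. Dialdehyde 43 supplies C12 to C12' with three E double bonds already in place, and is used in excess so that only one end reacts.

**28 from 26, 25, and 23 with 24 (C7=C8).** Phosphonate 24 brings C8–C11 and the C9 methyl in one olefination of the bridgehead aldehyde 23. Reduction of ester 25 to alcohol 26 and neutral conversion into the phosphonium salt follow; acid is avoided because the C6–O bond is tertiary and allylic.

**23 from 22, 21 and 20.** These steps adjust C7 to the aldehyde and mask O5. In 22 the C5 hydroxyl is β to the aldehyde, and its alkoxide could cleave C5–C6 and open the bicycle, so it is silylated before the basic olefination.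

**20 from 18, 17 and 15.** The ester carbon left by the ring contraction is removed by radical decarboxylation of acid 18, and the C5 hydroxyl comes from hydration of C4=C5 in 15. Hydration is placed first: a C2 radical with C4=C5 still present would be a norbornenyl-type homoallyl radical that closes to the nortricyclyl isomer. The hydration has to deliver oxygen to C5 from the exo face.

**15 from 12 and 13 (C1–C2).** This is the ring contraction. The C1–C2 bond is made by a 1,2-shift in diazo ketone 12 and the carbonyl carbon leaves the ring as the ester of methanol 13. Cutting here turns the awkward two-carbon bridge into the three-carbon bridge that a cycloaddition gives directly.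

**12 from 10, 9, and 4 with 7.** The diazo group goes to the only enolisable α-carbon of ketone 10. Racemate 9 is resolved, since the cycloaddition of furan 4 with the oxyallyl unit from dibromo ketone 7 has no stereocontrol element. That cycloaddition forms the C6–C1 and C3–C2 bonds and has to place the gem-dimethyl carbon next to the substituted bridgehead. Furan 4 comes from ester 1 by reduction to 2 and silylation with 3; 7 comes from ketone 5.

**42 from 40, 39, and 38 with 24.** The same C5 extension and phosphonium formation as in ring A, on the α-hydroxy aldehyde 38.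

**38 from 37 and 36 (C5'–O).** The trans diol comes from the syn epoxy alcohol 36 by attack of water at C5' with inversion. C5' is the tertiary carbon remote from the CH2OH group, and this is also the trans-diaxial mode of opening. C6' keeps its oxygen, cis to O3'.

**36 from 35, 34, 33, 31, 30 and 29.** Reagent-controlled epoxidation of allylic alcohol 35 sets C6'. Alcohol 35 comes from the vinyl triflate 33 by carbonylation (ester 34) and reduction. Triflate 33 comes from enone 31 by conjugate reduction and trapping. C3' is set by enantioselective reduction of the unhindered carbonyl of the achiral enedione 29.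

## Alternatives that were turned down

**Alternative 1:** The O–C6 bond of ring A is cut. In the forward direction a Lewis acid ionises the allylic C6–O bond of the syn epoxy dienoate A2, and the C3 hydroxyl captures C6 from the face it already occupies, giving the ring A dienoate A1.
- For: it is short and follows the likely biogenesis. The ring of A2 has exactly the configuration of epoxy alcohol 36, so both end groups would branch from one intermediate, with no resolution and roughly ten operations fewer. On step economy this alternative is clearly stronger.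
- Against: the outcome depends on how an allylic cation next to a dienoate partitions. Capture by O3 at C6 competes with capture by O5 at C8 (furanoid 5,8-epoxide), proton loss and 1,2-shifts, and the exo C5 hydroxyl results only if the cation is trapped on the face it was formed on.
- Comparison: the chosen strategy spends more steps but never ionises C6. The C3–O–C6 bridge is built by cycloaddition with both bridgeheads locked, and the C5 oxygen is added to a rigid bicycle from its open face.

**Alternative 2:** Both C–O bonds at C3' and C6' of ring B are cut at once. Dye-sensitised photo-oxygenation of the alkynyl diene A4 gives the endoperoxide A3 by [4+2] addition; O–O reduction would then give the cis-3',6'-diol with a C4'=C5' alkene and an alkyne for chain extension.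
- For: the cis relation of the two oxygens is guaranteed by the bicycle, and the sequence to this point is shorter than steps 17–22.
- Against: A4 is achiral, so A3 forms as a racemate. The remaining C5' hydroxyl must be placed trans to both existing oxygens, against the directing effect of two free hydroxyls. The cis 3,6-dioxygen pattern also cannot be closed to the ether bridge of ring A without inverting one centre, so the alternative leaves ring A unsolved.
- Comparison: it is as strong or stronger for ring B alone. The chosen strategy addresses the harder ring, and its ring B branch fixes absolute configuration by catalysis and the trans diol by a stereospecific opening.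

**Alternative 3:** Three bonds of ring A are cut (O–C3, C3–C4, C5–C6). A dirhodium carboxylate catalyst converts the acyclic diazodione A6 into a five-membered carbonyl ylide that adds to methyl methacrylate A7, closing both rings of the oxabicycle and giving the keto ester A5.
- For: it is the most convergent way to the bicycle, with C7, the gem-dimethyl carbon and the C5 methyl in place after one step.
- Against: the product is racemic unless a chiral catalyst stays bound to the ylide. Regiochemistry and exo/endo orientation of the methacrylate decide C5 and are not secured. C5 carries an ester where a hydroxyl is needed, so a carbon-to-oxygen exchange at a quaternary centre and removal of the C2 ketone next to C1 must follow.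
- Comparison: it reaches a bicycle in fewer steps than steps 1–7, but then needs at least as many corrections. The chosen strategy leaves only one superfluous carbon, at a secondary position, and introduces the C5 oxygen directly.

Key step: step 7

## Route

Step 1
Reactants: 1 methyl 3-methylfuran-2-carboxylate
Product: 2 (3-methylfuran-2-yl)methanol
Conditions: LiAlH4, Et2O, 0 °C; aq. NaOH work-up
Reagents that add atoms: none
Why: Aluminium hydride reduction of the ester stops at the primary alcohol; the furan ring is untouched and no stereocentre is involved.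

Step 2
Reactants: 2 (3-methylfuran-2-yl)methanol; 3 tert-butyl(chloro)dimethylsilane
Product: 4 tert-butyl(dimethyl)[(3-methylfuran-2-yl)methoxy]silane
Conditions: imidazole, DMF, 20 °C
Reagents that add atoms: none
Why: Imidazole-promoted silylation of a primary alcohol; the silyl ether keeps the furfuryl oxygen from ionising in the cycloaddition and should survive base, light and radical steps up to step 11.

Step 3
Reactants: 5 3-methylbutan-2-one
Product: 7 1,3-dibromo-3-methylbutan-2-one, via 3-bromo-3-methylbutan-2-one 6 (not isolated)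
Conditions: Br2 (2.0 equiv), HBr (cat.), CH2Cl2, 0 → 20 °C
Reagents that add atoms: bromine, BrBr
Why: Acid-catalysed α-bromination of a ketone: the more substituted enol reacts first to give the tertiary bromide 6, which can enolise only towards its methyl group, so the second bromine enters at C1.

Step 4
Reactants: 4 tert-butyl(dimethyl)[(3-methylfuran-2-yl)methoxy]silane; 7 1,3-dibromo-3-methylbutan-2-one
Product: 9 rac-1-{[tert-butyl(dimethyl)silyl]oxymethyl}-2,2,7-trimethyl-8-oxabicyclo[3.2.1]oct-6-en-3-one, via bromozinc enolate 8 (not isolated)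
Conditions: Zn–Cu couple, DME, −10 → 20 °C, dark
Reagents that add atoms: none
Why: [4+3] cycloaddition of a furan with the zinc oxyallyl cation released from 8 by loss of bromide; in the stepwise polar pathway the unhindered CH2 terminus should bond first to the free, most nucleophilic α-carbon of 4, and the tertiary terminus then closes on the oxocarbenium carbon bearing the silyloxymethyl group, placing the gem-dimethyl carbon beside the substituted bridgehead. Both bridgeheads form together and are cis by necessity, as a racemate.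

Step 5
Reactants: 9 rac-1-{[tert-butyl(dimethyl)silyl]oxymethyl}-2,2,7-trimethyl-8-oxabicyclo[3.2.1]oct-6-en-3-one
Product: 10 (1R,5R)-1-{[tert-butyl(dimethyl)silyl]oxymethyl}-2,2,7-trimethyl-8-oxabicyclo[3.2.1]oct-6-en-3-one
Conditions: preparative SFC on amylose tris(3,5-dimethylphenylcarbamate), CO2/i-PrOH
Reagents that add atoms: none
Why: Resolution of a racemate on a chiral stationary phase; the rigid ketone has no epimerisable centre, and the enantiomer kept is the one whose bridgeheads map onto C6 and C3 of ring A, to be confirmed by anomalous-dispersion X-ray analysis of a crystalline derivative.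

Step 6
Reactants: 10 (1R,5R)-1-{[tert-butyl(dimethyl)silyl]oxymethyl}-2,2,7-trimethyl-8-oxabicyclo[3.2.1]oct-6-en-3-one
Product: 12 (1R,5S)-4-diazo-1-{[tert-butyl(dimethyl)silyl]oxymethyl}-2,2,7-trimethyl-8-oxabicyclo[3.2.1]oct-6-en-3-one, via 4-trifluoroacetyl ketone 11 (not isolated)
Conditions: LiN(SiMe3)2, THF, −78 °C; CF3CO2CH2CF3; aq. HCl work-up; then 4-acetamidobenzenesulfonyl azide, Et3N, MeCN, 20 °C
Reagents that add atoms: 4-acetamidobenzenesulfonyl azide, CC(=O)Nc1ccc(cc1)S(=O)(=O)N=[N+]=[N-]
Why: Detrifluoroacetylative diazo transfer: C4 is the only enolisable α-carbon of 10, so its enolate is acylated regiospecifically to the 1,3-diketone 11, whose activated methine accepts the diazo group and loses the trifluoroacetyl group as the N-acyl sulfonamide. Both bridgeheads are spectators.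

Step 7
Reactants: 12 (1R,5S)-4-diazo-1-{[tert-butyl(dimethyl)silyl]oxymethyl}-2,2,7-trimethyl-8-oxabicyclo[3.2.1]oct-6-en-3-one; 13 methanol
Product: 15 methyl (1S,2S,4R)-4-{[tert-butyl(dimethyl)silyl]oxymethyl}-3,3,5-trimethyl-7-oxabicyclo[2.2.1]hept-5-ene-2-carboxylate (endo ester), via ketene 14 (not isolated)
Conditions: hν (350 nm, Pyrex), MeOH, 0 °C
Reagents that add atoms: none
Why: Wolff rearrangement of a cyclic α-diazo ketone with ring contraction: light expels N2 and, because the ring locks the diazo ketone in the s-Z geometry, the bond from the gem-dimethyl carbon (C1) to the carbonyl carbon migrates in concert to the diazo carbon (C2) and gives ketene 14. Methanol 13 adds to the ketene and the resulting enol is protonated at C2, preferentially from the open exo face, so the ester should be endo; this centre is erased in step 10 and either epimer serves. The closest known reaction type is the photochemical contraction of bicyclic α-diazo ketones such as diazo norbornanones to bicyclo[2.1.1]hexane esters, which builds far more strain than the present change from a bicyclo[3.2.1]octene to a 7-oxabicyclo[2.2.1]heptene. The oxolane ring (O7–C6–C1–C2–C3) is closed by a 1,2-shift that forms the C1–C2 bond, not by a cyclisation, so no ring-closure geometry has to be met. The migrating carbon is quaternary and not stereogenic, and both bridgeheads and the C4=C5 alkene are spectators, so the absolute configuration of 10 is carried over unchanged. The selectivity needed is rearrangement over O–H insertion into methanol, 1,2-hydrogen shift and alkene cyclopropanation: the s-Z lock favours the concerted path, the only hydrogen next to the carbene centre sits on a bridgehead and would give an anti-Bredt alkene, and addition to C4=C5 would give a bicyclobutane. The silyl ether and the isolated alkene do not absorb at 350 nm.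

Step 8
Reactants: 15 methyl (1S,2S,4R)-4-{[tert-butyl(dimethyl)silyl]oxymethyl}-3,3,5-trimethyl-7-oxabicyclo[2.2.1]hept-5-ene-2-carboxylate
Product: 17 methyl (1S,2S,4R,5R)-4-{[tert-butyl(dimethyl)silyl]oxymethyl}-5-hydroxy-3,3,5-trimethyl-7-oxabicyclo[2.2.1]heptane-2-carboxylate (5-exo hydroxyl), via tertiary hydroperoxide 16 (not isolated)
Conditions: Co(acac)2 (20 mol %), PhSiH3, O2 (1 atm), i-PrOH, 20 °C; then PPh3
Reagents that add atoms: dioxygen, O=O
Why: Mukaiyama hydration by hydrogen-atom transfer: the cobalt hydride gives H to C4 and the tertiary C5 radical is trapped by O2 (Markovnikov), the hydroperoxide 16 being reduced by the phosphine. The endo face of C5 is blocked by the endo methyl of C1, so oxygen should enter exo and set the C5 hydroxyl syn to the oxygen bridge.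

Step 9
Reactants: 17 methyl (1S,2S,4R,5R)-4-{[tert-butyl(dimethyl)silyl]oxymethyl}-5-hydroxy-3,3,5-trimethyl-7-oxabicyclo[2.2.1]heptane-2-carboxylate
Product: 18 (1S,2S,4R,5R)-4-{[tert-butyl(dimethyl)silyl]oxymethyl}-5-hydroxy-3,3,5-trimethyl-7-oxabicyclo[2.2.1]heptane-2-carboxylic acid
Conditions: LiOH, THF/MeOH/H2O, 50 °C; then 1 M HCl to pH 3, 0 °C
Reagents that add atoms: lithium hydroxide, [Li+].[OH-]
Why: Saponification of a hindered methyl ester by acyl–oxygen cleavage; base may epimerise C2, which is of no consequence, and the silyl ether and tertiary alcohol are stable to hydroxide and to brief cold acidification.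

Step 10
Reactants: 18 (1S,2S,4R,5R)-4-{[tert-butyl(dimethyl)silyl]oxymethyl}-5-hydroxy-3,3,5-trimethyl-7-oxabicyclo[2.2.1]heptane-2-carboxylic acid
Product: 20 (1R,2R,4R)-1-{[tert-butyl(dimethyl)silyl]oxymethyl}-2,6,6-trimethyl-7-oxabicyclo[2.2.1]heptan-2-ol, via O-acyl thiohydroxamate 19 (not isolated)
Conditions: 1-hydroxypyridine-2(1H)-thione, DCC, DMAP (cat.), CH2Cl2, 0 → 20 °C, dark; then t-BuSH, hν (tungsten lamp), 20 °C
Reagents that add atoms: none
Why: Barton reductive decarboxylation: the thiohydroxamate ester 19 fragments under visible light to CO2 and a secondary C2 radical that takes hydrogen from the thiol. With the alkene already hydrated the radical has no cyclisation or favourable β-scission path, and C2 becomes a methylene group.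

Step 11
Reactants: 20 (1R,2R,4R)-1-{[tert-butyl(dimethyl)silyl]oxymethyl}-2,6,6-trimethyl-7-oxabicyclo[2.2.1]heptan-2-ol
Product: 21 (1R,2R,4R)-1-(hydroxymethyl)-2,6,6-trimethyl-7-oxabicyclo[2.2.1]heptan-2-ol
Conditions: Bu4NF, THF, 20 °C; aq. NH4Cl
Reagents that add atoms: none
Why: Fluoride cleaves the primary silyl ether; the tertiary alcohol and the oxygen bridge are inert.

Step 12
Reactants: 21 (1R,2R,4R)-1-(hydroxymethyl)-2,6,6-trimethyl-7-oxabicyclo[2.2.1]heptan-2-ol
Product: 22 (1S,2R,4R)-2-hydroxy-2,6,6-trimethyl-7-oxabicyclo[2.2.1]heptane-1-carbaldehyde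
Conditions: TEMPO (10 mol %), PhI(OAc)2, CH2Cl2, 20 °C
Reagents that add atoms: none
Why: Oxoammonium oxidation is selective for the primary alcohol; the tertiary alcohol cannot be oxidised, the aldehyde has no α-hydrogen, the 1,3-diol is not cleaved, and the near-neutral medium avoids retro-aldol opening.

Step 13
Reactants: 22 (1S,2R,4R)-2-hydroxy-2,6,6-trimethyl-7-oxabicyclo[2.2.1]heptane-1-carbaldehyde
Product: 23 (1S,2R,4R)-2,6,6-trimethyl-2-(triethylsilyloxy)-7-oxabicyclo[2.2.1]heptane-1-carbaldehyde
Conditions: Et3SiOTf, 2,6-lutidine, CH2Cl2, −78 → 0 °C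
Reagents that add atoms: triethylsilyl trifluoromethanesulfonate, CC[Si](CC)(CC)OS(=O)(=O)C(F)(F)F
Why: A silyl triflate with a hindered pyridine base silylates the tertiary alcohol, and the aldehyde cannot form a silyl enol ether; masking O5 removes the alkoxide that could cleave the C5–C6 bond by retro-aldol reaction in the basic olefination that follows.

Step 14
Reactants: 23 (1S,2R,4R)-2,6,6-trimethyl-2-(triethylsilyloxy)-7-oxabicyclo[2.2.1]heptane-1-carbaldehyde; 24 ethyl (2E)-4-(diethoxyphosphoryl)-3-methylbut-2-enoate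
Product: 25 ethyl (2E,4E)-3-methyl-5-[(1S,2R,4R)-2,6,6-trimethyl-2-(triethylsilyloxy)-7-oxabicyclo[2.2.1]heptan-1-yl]penta-2,4-dienoate
Conditions: LiN(SiMe3)2, THF/DMPU, −78 → 0 °C
Reagents that add atoms: none
Why: Horner–Wadsworth–Emmons olefination with the vinylogous phosphonate adds C8–C11 in one step and gives the E C7=C8 bond; the C9=C10 bond forms mainly E from the equilibrating allylic anion, and the minor 9Z isomer is removed by chromatography.

Step 15
Reactants: 25 ethyl (2E,4E)-3-methyl-5-[(1S,2R,4R)-2,6,6-trimethyl-2-(triethylsilyloxy)-7-oxabicyclo[2.2.1]heptan-1-yl]penta-2,4-dienoate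
Product: 26 (2E,4E)-3-methyl-5-[(1S,2R,4R)-2,6,6-trimethyl-2-(triethylsilyloxy)-7-oxabicyclo[2.2.1]heptan-1-yl]penta-2,4-dien-1-ol
Conditions: i-Bu2AlH, CH2Cl2, −78 °C; aq. potassium sodium tartrate (KNaC4H4O6)
Reagents that add atoms: none
Why: Aluminium hydride reduces the dienoate to the allylic alcohol without conjugate reduction at low temperature; the silyl ether and the oxygen bridge are unaffected.

Step 16
Reactants: 26 (2E,4E)-3-methyl-5-[(1S,2R,4R)-2,6,6-trimethyl-2-(triethylsilyloxy)-7-oxabicyclo[2.2.1]heptan-1-yl]penta-2,4-dien-1-ol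
Product: 28 {(2E,4E)-3-methyl-5-[(1S,2R,4R)-2,6,6-trimethyl-2-(triethylsilyloxy)-7-oxabicyclo[2.2.1]heptan-1-yl]penta-2,4-dienyl}triphenylphosphonium bromide, via allylic bromide 27 (not isolated)
Conditions: CBr4 (1.05 equiv), PPh3 (1.1 equiv), CH2Cl2, −20 °C; then PPh3 (1.2 equiv), 20 °C
Reagents that add atoms: tetrabromomethane, BrC(Br)(Br)Br; triphenylphosphine, c1ccc(cc1)P(c1ccccc1)c1ccccc1
Why: Appel bromination of the primary allylic alcohol under neutral conditions, then SN2 quaternisation of bromide 27 by the phosphine; acid is avoided because the C6–O bond is tertiary and allylic.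

Step 17
Reactants: 29 2,6,6-trimethylcyclohex-2-ene-1,4-dione
Product: 30 (4R)-4-hydroxy-2,6,6-trimethylcyclohex-2-en-1-one
Conditions: RuCl[(R,R)-TsDPEN](p-cymene) (1 mol %), HCO2H/Et3N (5:2), CH2Cl2, 20 °C
Reagents that add atoms: none
Why: Noyori asymmetric transfer hydrogenation: only the C4 carbonyl is unhindered (C1 lies between a quaternary carbon and a methyl-bearing alkene carbon), and the alkenyl group takes the place of the aryl group of an aryl ketone, from which the (R,R) ligand is expected to give the R alcohol; should the sense prove opposite, the antipodal ligand is used. This sets C3'.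

Step 18
Reactants: 30 (4R)-4-hydroxy-2,6,6-trimethylcyclohex-2-en-1-one
Product: 31 (4R)-4-{[tert-butyl(diphenyl)silyl]oxy}-2,6,6-trimethylcyclohex-2-en-1-one
Conditions: t-BuPh2SiCl, imidazole, DMF, 20 °C
Reagents that add atoms: tert-butyl(chloro)diphenylsilane, CC(C)(C)[Si](Cl)(c1ccccc1)c1ccccc1
Why: Silylation of the secondary alcohol; the diphenylsilyl ether is chosen because it has to survive the aqueous acid of step 23 and all hydride and base steps until step 30.

Step 19
Reactants: 31 (4R)-4-{[tert-butyl(diphenyl)silyl]oxy}-2,6,6-trimethylcyclohex-2-en-1-one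
Product: 33 (4S)-4-{[tert-butyl(diphenyl)silyl]oxy}-2,6,6-trimethylcyclohex-1-en-1-yl trifluoromethanesulfonate, via lithium enolate 32 (not isolated)
Conditions: LiBH(s-Bu)3, THF, −78 °C; then PhNTf2, −78 → 0 °C
Reagents that add atoms: N-phenylbis(trifluoromethanesulfonimide), O=S(=O)(N(c1ccccc1)S(=O)(=O)C(F)(F)F)C(F)(F)F
Why: Conjugate reduction of the enone by the bulky borohydride (1,2-attack is blocked by the gem-dimethyl group) gives enolate 32 regiospecifically at C5'=C6', and O-triflation traps it as the tetrasubstituted vinyl triflate; a C5' stereocentre never forms.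

Step 20
Reactants: 33 (4S)-4-{[tert-butyl(diphenyl)silyl]oxy}-2,6,6-trimethylcyclohex-1-en-1-yl trifluoromethanesulfonate; 13 methanol
Product: 34 methyl (4S)-4-{[tert-butyl(diphenyl)silyl]oxy}-2,6,6-trimethylcyclohex-1-ene-1-carboxylate
Conditions: Pd(OAc)2 (5 mol %), PPh3, CO (1 atm), Et3N, DMF, 60 °C
Reagents that add atoms: carbon monoxide, [C-]#[O+]
Why: Palladium-catalysed alkoxycarbonylation of a vinyl triflate: oxidative addition to zerovalent palladium, CO insertion and methanolysis of the acyl complex install C7' as an ester; CO is small enough for the hindered position.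

Step 21
Reactants: 34 methyl (4S)-4-{[tert-butyl(diphenyl)silyl]oxy}-2,6,6-trimethylcyclohex-1-ene-1-carboxylate
Product: 35 [(4S)-4-{[tert-butyl(diphenyl)silyl]oxy}-2,6,6-trimethylcyclohex-1-en-1-yl]methanol
Conditions: i-Bu2AlH, toluene, −78 → 0 °C; aq. potassium sodium tartrate (KNaC4H4O6)
Reagents that add atoms: none
Why: 1,2-Reduction of the unsaturated ester to the primary allylic alcohol.

Step 22
Reactants: 35 [(4S)-4-{[tert-butyl(diphenyl)silyl]oxy}-2,6,6-trimethylcyclohex-1-en-1-yl]methanol
Product: 36 {4-{[tert-butyl(diphenyl)silyl]oxy}-2,2,6-trimethyl-7-oxabicyclo[4.1.0]heptan-1-yl}methanol with the oxirane oxygen cis to the silyloxy group (syn epoxide)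
Conditions: Ti(OiPr)4 (30 mol %), D-(−)-diethyl tartrate (36 mol %), t-BuOOH, 4 Å MS, CH2Cl2, −20 °C
Reagents that add atoms: tert-butyl hydroperoxide, CC(C)(C)OO
Why: Sharpless asymmetric epoxidation of a primary allylic alcohol under reagent control: with the D-(−)-tartrate the oxygen should be delivered to the face of C5'=C6' that carries the C3' silyloxy group, giving the syn epoxide and setting C6'. The diastereomer that arises from any minor enantiomer of 35 is separable, which raises the enantiomeric purity.

Step 23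
Reactants: 36 syn epoxy alcohol
Product: 37 (1R,2S,4R)-4-{[tert-butyl(diphenyl)silyl]oxy}-1-(hydroxymethyl)-2,6,6-trimethylcyclohexane-1,2-diol
Conditions: HClO4 (5 mol %), THF/H2O (3:1), 0 → 20 °C
Reagents that add atoms: water, O
Why: Acid-catalysed hydrolysis of a 2,3-epoxy alcohol at the distal carbon: water attacks C5' with inversion because C5' is the tertiary carbon remote from the electron-withdrawing CH2OH group and is not neopentyl, and because this trans-diaxial (Fürst–Plattner) opening leads to the chair with the silyloxy group equatorial. C6' keeps its oxygen, so the diol is trans, with O6' cis and O5' trans to O3'.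

Step 24
Reactants: 37 (1R,2S,4R)-4-{[tert-butyl(diphenyl)silyl]oxy}-1-(hydroxymethyl)-2,6,6-trimethylcyclohexane-1,2-diol
Product: 38 (1S,2S,4R)-4-{[tert-butyl(diphenyl)silyl]oxy}-1,2-dihydroxy-2,6,6-trimethylcyclohexane-1-carbaldehyde
Conditions: SO3·pyridine, DMSO, Et3N, CH2Cl2, 0 °C
Reagents that add atoms: none
Why: Parikh–Doering oxidation converts only the primary alcohol; the tertiary alcohols are inert, activated DMSO does not cleave 1,2-diols, and the aldehyde has no α-hydrogen.

Step 25
Reactants: 38 (1S,2S,4R)-4-{[tert-butyl(diphenyl)silyl]oxy}-1,2-dihydroxy-2,6,6-trimethylcyclohexane-1-carbaldehyde; 24 ethyl (2E)-4-(diethoxyphosphoryl)-3-methylbut-2-enoate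
Product: 39 ethyl (2E,4E)-5-[(1S,2S,4R)-4-{[tert-butyl(diphenyl)silyl]oxy}-1,2-dihydroxy-2,6,6-trimethylcyclohexyl]-3-methylpenta-2,4-dienoate
Conditions: 24 (3 equiv), LiN(SiMe3)2 (3 equiv), THF/DMPU, −78 → 0 °C
Reagents that add atoms: none
Why: Horner–Wadsworth–Emmons olefination as in step 14; excess phosphonate anion takes up the two hydroxyl protons, and addition to the aldehyde at low temperature should be faster than α-ketol rearrangement of the alkoxide.

Step 26
Reactants: 39 ethyl (2E,4E)-5-[(1S,2S,4R)-4-{[tert-butyl(diphenyl)silyl]oxy}-1,2-dihydroxy-2,6,6-trimethylcyclohexyl]-3-methylpenta-2,4-dienoate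
Product: 40 (1S,2S,4R)-4-{[tert-butyl(diphenyl)silyl]oxy}-1-[(1E,3E)-5-hydroxy-3-methylpenta-1,3-dienyl]-2,6,6-trimethylcyclohexane-1,2-diol
Conditions: i-Bu2AlH (5 equiv), CH2Cl2, −78 °C; aq. potassium sodium tartrate (KNaC4H4O6)
Reagents that add atoms: none
Why: Ester to allylic alcohol with excess hydride, the free hydroxyls being carried as aluminium alkoxides.

Step 27
Reactants: 40 (1S,2S,4R)-4-{[tert-butyl(diphenyl)silyl]oxy}-1-[(1E,3E)-5-hydroxy-3-methylpenta-1,3-dienyl]-2,6,6-trimethylcyclohexane-1,2-diol
Product: 42 {(2E,4E)-5-[(1S,2S,4R)-4-{[tert-butyl(diphenyl)silyl]oxy}-1,2-dihydroxy-2,6,6-trimethylcyclohexyl]-3-methylpenta-2,4-dienyl}triphenylphosphonium bromide, via allylic bromide 41 (not isolated)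
Conditions: CBr4 (1.05 equiv), PPh3 (1.1 equiv), CH2Cl2, −30 °C; then PPh3 (1.2 equiv), 20 °C
Reagents that add atoms: tetrabromomethane, BrC(Br)(Br)Br; triphenylphosphine, c1ccc(cc1)P(c1ccccc1)c1ccccc1
Why: Appel bromination is selective for the primary allylic alcohol over the two tertiary ones at low temperature, and bromide 41 is quaternised in the same flask; neutral conditions spare the tertiary allylic C6' hydroxyl.

Step 28
Reactants: 42 ring B phosphonium bromide; 43 (2E,4E,6E)-2,7-dimethylocta-2,4,6-trienedial
Product: 45 (2E,4E,6E,8E,10E,12E)-13-[(1S,2S,4R)-4-{[tert-butyl(diphenyl)silyl]oxy}-1,2-dihydroxy-2,6,6-trimethylcyclohexyl]-2,7,11-trimethyltrideca-2,4,6,8,10,12-hexaenal, via 8Z isomer 44 (not isolated)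
Conditions: 43 (3 equiv), NaOMe, MeOH/CH2Cl2, 0 → 20 °C; then EtOAc, 70 °C, Ar, dark
Reagents that add atoms: none
Why: Wittig olefination of the semi-stabilised allylic ylide with one aldehyde group of 43, used in excess to suppress double condensation; the new C11'=C12' bond forms as an E/Z mixture, and the Z isomer 44, strained by the clash of H-10' with the C13' methyl group, should isomerise thermally to the all-E aldehyde.

Step 29
Reactants: 28 ring A phosphonium bromide; 45 C25 aldehyde
Product: 47 (3R,5R,6S,3'R,5'S,6'S)-3'-O-[tert-butyl(diphenyl)silyl]-5-O-(triethylsilyl)-3,6-epoxy-5,6,5',6'-tetrahydro-β,β-carotene-5,3',5',6'-tetrol, via 11Z isomer 46 (not isolated)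
Conditions: NaOMe, MeOH/CH2Cl2, 20 °C; then EtOAc, 70 °C, Ar, dark
Reagents that add atoms: none
Why: The second Wittig olefination joins the halves at C11=C12; all six stereocentres arrive with the fragments, and the hindered 11Z isomer 46 should again relax to the all-E polyene on heating.

Step 30
Reactants: 47 bis-silyl ether of the target
Product: 48 (3R,5R,6S,3'R,5'S,6'S)-3,6-epoxy-5,6,5',6'-tetrahydro-β,β-carotene-5,3',5',6'-tetrol (CNP0261804.1)
Conditions: Bu4NF, THF, 0 → 40 °C, dark; aq. NH4Cl
Reagents that add atoms: none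
Why: Fluoride removes the secondary diphenylsilyl ether and the tertiary triethylsilyl ether in one operation under non-acidic conditions that the polyene and the two allylic C–O bonds tolerate.

## Compound list

1 | methyl 3-methylfuran-2-carboxylate | COC(=O)c1occc1C | starting material
2 | (3-methylfuran-2-yl)methanol | OCc1occc1C | intermediate
3 | tert-butyl(chloro)dimethylsilane | CC(C)(C)[Si](C)(C)Cl | starting material
4 | tert-butyl(dimethyl)[(3-methylfuran-2-yl)methoxy]silane | CC(C)(C)[Si](C)(C)OCc1occc1C | intermediate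
5 | 3-methylbutan-2-one | CC(C)C(C)=O | starting material
6 | 3-bromo-3-methylbutan-2-one | CC(=O)C(C)(C)Br | intermediate (not isolated)
7 | 1,3-dibromo-3-methylbutan-2-one | BrCC(=O)C(C)(C)Br | intermediate
8 | bromozinc enolate of 7 (1-bromo-3-methylbut-2-en-2-yloxyzinc bromide) | BrCC(O[Zn]Br)=C(C)C | intermediate (not isolated)
9 | rac-1-{[tert-butyl(dimethyl)silyl]oxymethyl}-2,2,7-trimethyl-8-oxabicyclo[3.2.1]oct-6-en-3-one (racemate, bridgeheads cis by necessity) | CC(C)(C)[Si](C)(C)OCC12OC(CC(=O)C1(C)C)C=C2C | intermediate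
10 | (1R,5R)-1-{[tert-butyl(dimethyl)silyl]oxymethyl}-2,2,7-trimethyl-8-oxabicyclo[3.2.1]oct-6-en-3-one | CC(C)(C)[Si](C)(C)OC[C@]12O[C@H](CC(=O)C1(C)C)C=C2C | intermediate
11 | 4-trifluoroacetyl derivative of 10 (C4 epimers and enol form) | CC(C)(C)[Si](C)(C)OC[C@]12O[C@H](C(C(=O)C(F)(F)F)C(=O)C1(C)C)C=C2C | intermediate (not isolated)
12 | (1R,5S)-4-diazo-1-{[tert-butyl(dimethyl)silyl]oxymethyl}-2,2,7-trimethyl-8-oxabicyclo[3.2.1]oct-6-en-3-one | CC(C)(C)[Si](C)(C)OC[C@]12O[C@H](C(=[N+]=[N-])C(=O)C1(C)C)C=C2C | intermediate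
13 | methanol | CO | starting material
14 | (1S,4R)-4-{[tert-butyl(dimethyl)silyl]oxymethyl}-3,3,5-trimethyl-2-(oxomethylidene)-7-oxabicyclo[2.2.1]hept-5-ene (ketene) | CC(C)(C)[Si](C)(C)OC[C@]12O[C@H](C(=C=O)C1(C)C)C=C2C | intermediate (not isolated)
15 | methyl (1S,2S,4R)-4-{[tert-butyl(dimethyl)silyl]oxymethyl}-3,3,5-trimethyl-7-oxabicyclo[2.2.1]hept-5-ene-2-carboxylate (endo ester) | CC(C)(C)[Si](C)(C)OC[C@]12O[C@H]([C@@H](C(=O)OC)C1(C)C)C=C2C | intermediate
16 | 5-exo-hydroperoxide corresponding to 17 | CC(C)(C)[Si](C)(C)OC[C@]12O[C@H]([C@@H](C(=O)OC)C1(C)C)C[C@@]2(C)OO | intermediate (not isolated)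
17 | methyl (1S,2S,4R,5R)-4-{[tert-butyl(dimethyl)silyl]oxymethyl}-5-hydroxy-3,3,5-trimethyl-7-oxabicyclo[2.2.1]heptane-2-carboxylate (5-exo OH) | CC(C)(C)[Si](C)(C)OC[C@]12O[C@H]([C@@H](C(=O)OC)C1(C)C)C[C@@]2(C)O | intermediate
18 | (1S,2S,4R,5R)-4-{[tert-butyl(dimethyl)silyl]oxymethyl}-5-hydroxy-3,3,5-trimethyl-7-oxabicyclo[2.2.1]heptane-2-carboxylic acid | CC(C)(C)[Si](C)(C)OC[C@]12O[C@H]([C@@H](C(=O)O)C1(C)C)C[C@@]2(C)O | intermediate
19 | 2-thioxopyridin-1(2H)-yl ester of 18 (O-acyl thiohydroxamate) | CC(C)(C)[Si](C)(C)OC[C@]12O[C@H]([C@@H](C(=O)ON3C=CC=CC3=S)C1(C)C)C[C@@]2(C)O | intermediate (not isolated)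
20 | (1R,2R,4R)-1-{[tert-butyl(dimethyl)silyl]oxymethyl}-2,6,6-trimethyl-7-oxabicyclo[2.2.1]heptan-2-ol | CC(C)(C)[Si](C)(C)OC[C@]12O[C@H](CC1(C)C)C[C@@]2(C)O | intermediate
21 | (1R,2R,4R)-1-(hydroxymethyl)-2,6,6-trimethyl-7-oxabicyclo[2.2.1]heptan-2-ol | OC[C@]12O[C@H](CC1(C)C)C[C@@]2(C)O | intermediate
22 | (1S,2R,4R)-2-hydroxy-2,6,6-trimethyl-7-oxabicyclo[2.2.1]heptane-1-carbaldehyde | O=C[C@]12O[C@H](CC1(C)C)C[C@@]2(C)O | intermediate
23 | (1S,2R,4R)-2,6,6-trimethyl-2-(triethylsilyloxy)-7-oxabicyclo[2.2.1]heptane-1-carbaldehyde | O=C[C@]12O[C@H](CC1(C)C)C[C@@]2(C)O[Si](CC)(CC)CC | intermediate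
24 | ethyl (2E)-4-(diethoxyphosphoryl)-3-methylbut-2-enoate (triethyl 3-methyl-4-phosphonocrotonate) | CCOC(=O)/C=C(\C)CP(=O)(OCC)OCC | starting material
25 | ethyl (2E,4E)-3-methyl-5-[(1S,2R,4R)-2,6,6-trimethyl-2-(triethylsilyloxy)-7-oxabicyclo[2.2.1]heptan-1-yl]penta-2,4-dienoate | CCOC(=O)/C=C(C)/C=C/[C@]12O[C@H](CC1(C)C)C[C@@]2(C)O[Si](CC)(CC)CC | intermediate
26 | (2E,4E)-3-methyl-5-[(1S,2R,4R)-2,6,6-trimethyl-2-(triethylsilyloxy)-7-oxabicyclo[2.2.1]heptan-1-yl]penta-2,4-dien-1-ol | OC/C=C(C)/C=C/[C@]12O[C@H](CC1(C)C)C[C@@]2(C)O[Si](CC)(CC)CC | intermediate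
27 | allylic bromide corresponding to 26 | BrC/C=C(C)/C=C/[C@]12O[C@H](CC1(C)C)C[C@@]2(C)O[Si](CC)(CC)CC | intermediate (not isolated)
28 | {(2E,4E)-3-methyl-5-[(1S,2R,4R)-2,6,6-trimethyl-2-(triethylsilyloxy)-7-oxabicyclo[2.2.1]heptan-1-yl]penta-2,4-dienyl}triphenylphosphonium bromide | [Br-].C(/C=C(C)/C=C/[C@]12O[C@H](CC1(C)C)C[C@@]2(C)O[Si](CC)(CC)CC)[P+](c1ccccc1)(c1ccccc1)c1ccccc1 | intermediate
29 | 2,6,6-trimethylcyclohex-2-ene-1,4-dione (ketoisophorone) | CC1=CC(=O)CC(C)(C)C1=O | starting material
30 | (4R)-4-hydroxy-2,6,6-trimethylcyclohex-2-en-1-one | O=C1C(C)(C)C[C@@H](O)C=C1C | intermediate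
31 | (4R)-4-{[tert-butyl(diphenyl)silyl]oxy}-2,6,6-trimethylcyclohex-2-en-1-one | O=C1C(C)(C)C[C@@H](O[Si](c2ccccc2)(c2ccccc2)C(C)(C)C)C=C1C | intermediate
32 | lithium (4S)-4-{[tert-butyl(diphenyl)silyl]oxy}-2,6,6-trimethylcyclohex-1-en-1-olate | [Li+].[O-]C1=C(C)C[C@H](O[Si](c2ccccc2)(c2ccccc2)C(C)(C)C)CC1(C)C | intermediate (not isolated)
33 | (4S)-4-{[tert-butyl(diphenyl)silyl]oxy}-2,6,6-trimethylcyclohex-1-en-1-yl trifluoromethanesulfonate | O=S(=O)(OC1=C(C)C[C@H](O[Si](c2ccccc2)(c2ccccc2)C(C)(C)C)CC1(C)C)C(F)(F)F | intermediate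
34 | methyl (4S)-4-{[tert-butyl(diphenyl)silyl]oxy}-2,6,6-trimethylcyclohex-1-ene-1-carboxylate | COC(=O)C1=C(C)C[C@H](O[Si](c2ccccc2)(c2ccccc2)C(C)(C)C)CC1(C)C | intermediate
35 | [(4S)-4-{[tert-butyl(diphenyl)silyl]oxy}-2,6,6-trimethylcyclohex-1-en-1-yl]methanol | OCC1=C(C)C[C@H](O[Si](c2ccccc2)(c2ccccc2)C(C)(C)C)CC1(C)C | intermediate
36 | {4-{[tert-butyl(diphenyl)silyl]oxy}-2,2,6-trimethyl-7-oxabicyclo[4.1.0]heptan-1-yl}methanol, oxirane oxygen cis to the silyloxy group (syn epoxide) | OC[C@]12C(C)(C)C[C@@H](O[Si](c3ccccc3)(c3ccccc3)C(C)(C)C)C[C@@]1(C)O2 | intermediate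
37 | (1R,2S,4R)-4-{[tert-butyl(diphenyl)silyl]oxy}-1-(hydroxymethyl)-2,6,6-trimethylcyclohexane-1,2-diol | OC[C@]1(O)C(C)(C)C[C@@H](O[Si](c2ccccc2)(c2ccccc2)C(C)(C)C)C[C@]1(C)O | intermediate
38 | (1S,2S,4R)-4-{[tert-butyl(diphenyl)silyl]oxy}-1,2-dihydroxy-2,6,6-trimethylcyclohexane-1-carbaldehyde | O=C[C@]1(O)C(C)(C)C[C@@H](O[Si](c2ccccc2)(c2ccccc2)C(C)(C)C)C[C@]1(C)O | intermediate
39 | ethyl (2E,4E)-5-[(1S,2S,4R)-4-{[tert-butyl(diphenyl)silyl]oxy}-1,2-dihydroxy-2,6,6-trimethylcyclohexyl]-3-methylpenta-2,4-dienoate | CCOC(=O)/C=C(C)/C=C/[C@]1(O)C(C)(C)C[C@@H](O[Si](c2ccccc2)(c2ccccc2)C(C)(C)C)C[C@]1(C)O | intermediate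
40 | (1S,2S,4R)-4-{[tert-butyl(diphenyl)silyl]oxy}-1-[(1E,3E)-5-hydroxy-3-methylpenta-1,3-dienyl]-2,6,6-trimethylcyclohexane-1,2-diol | OC/C=C(C)/C=C/[C@]1(O)C(C)(C)C[C@@H](O[Si](c2ccccc2)(c2ccccc2)C(C)(C)C)C[C@]1(C)O | intermediate
41 | allylic bromide corresponding to 40 | BrC/C=C(C)/C=C/[C@]1(O)C(C)(C)C[C@@H](O[Si](c2ccccc2)(c2ccccc2)C(C)(C)C)C[C@]1(C)O | intermediate (not isolated)
42 | {(2E,4E)-5-[(1S,2S,4R)-4-{[tert-butyl(diphenyl)silyl]oxy}-1,2-dihydroxy-2,6,6-trimethylcyclohexyl]-3-methylpenta-2,4-dienyl}triphenylphosphonium bromide | [Br-].C(/C=C(C)/C=C/[C@]1(O)C(C)(C)C[C@@H](O[Si](c2ccccc2)(c2ccccc2)C(C)(C)C)C[C@]1(C)O)[P+](c1ccccc1)(c1ccccc1)c1ccccc1 | intermediate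
43 | (2E,4E,6E)-2,7-dimethylocta-2,4,6-trienedial | O=C/C(C)=C/C=C/C=C(C)/C=O | starting material
44 | (2E,4E,6E,8Z,10E,12E) isomer of 45 (11'Z in carotenoid numbering) | O=C/C(C)=C/C=C/C=C(C)/C=C\C=C(C)\C=C\[C@]1(O)C(C)(C)C[C@@H](O[Si](c2ccccc2)(c2ccccc2)C(C)(C)C)C[C@]1(C)O | intermediate (not isolated)
45 | (2E,4E,6E,8E,10E,12E)-13-[(1S,2S,4R)-4-{[tert-butyl(diphenyl)silyl]oxy}-1,2-dihydroxy-2,6,6-trimethylcyclohexyl]-2,7,11-trimethyltrideca-2,4,6,8,10,12-hexaenal | O=C/C(C)=C/C=C/C=C(C)/C=C/C=C(C)/C=C/[C@]1(O)C(C)(C)C[C@@H](O[Si](c2ccccc2)(c2ccccc2)C(C)(C)C)C[C@]1(C)O | intermediate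
46 | 11Z isomer of 47 | CC(/C=C\C=C(C)\C=C\[C@]12O[C@H](CC1(C)C)C[C@@]2(C)O[Si](CC)(CC)CC)=C\C=C\C=C(C)\C=C\C=C(C)\C=C\[C@]1(O)C(C)(C)C[C@@H](O[Si](c2ccccc2)(c2ccccc2)C(C)(C)C)C[C@]1(C)O | intermediate (not isolated)
47 | (3R,5R,6S,3'R,5'S,6'S)-3'-O-[tert-butyl(diphenyl)silyl]-5-O-(triethylsilyl)-3,6-epoxy-5,6,5',6'-tetrahydro-β,β-carotene-5,3',5',6'-tetrol (all-E) | CC(/C=C/C=C(C)/C=C/[C@]12O[C@H](CC1(C)C)C[C@@]2(C)O[Si](CC)(CC)CC)=C\C=C\C=C(C)\C=C\C=C(C)\C=C\[C@]1(O)C(C)(C)C[C@@H](O[Si](c2ccccc2)(c2ccccc2)C(C)(C)C)C[C@]1(C)O | intermediate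
48 | (3R,5R,6S,3'R,5'S,6'S)-3,6-epoxy-5,6,5',6'-tetrahydro-β,β-carotene-5,3',5',6'-tetrol (all-E) | CC(/C=C/C=C(C)/C=C/[C@]12O[C@H](CC1(C)C)C[C@@]2(C)O)=C\C=C\C=C(C)\C=C\C=C(C)\C=C\[C@]1(O)C(C)(C)C[C@@H](O)C[C@]1(C)O | target

## Step count and least certain steps

Total: 30 steps. Longest linear sequence: 17 steps (1, 2, 4–16, 29, 30); the ring B branch (17–28) is 12 steps before the union.

**Step 7 (key step).** The carbene may insert into the O–H bond of methanol instead of rearranging, or the strained ketene may form slowly and the excited diazo ketone may decay by other paths, because the contraction adds ring strain. Fallback: from 10, the lithium enolate is brominated with NBS to the 4-bromo ketone F1. NaOMe in MeOH then induces a quasi-Favorskii (semibenzilic) rearrangement: methoxide adds to the carbonyl and the same C–C bond shifts to C4 with loss of bromide, which gives ester 15 directly (the C2 epimer is immaterial). This replaces the carbene by an ionic 1,2-shift.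

**Step 4.** The cycloaddition may bond the tertiary terminus to the free α-carbon of the furan, which puts the gem-dimethyl group beside the CH bridgehead, or the furan may be consumed by simple electrophilic substitution. Fallback: from 4, cycloaddition with the symmetrical oxyallyl cation from 1,1,3,3-tetrabromoacetone and Zn–Cu gives the dibromo adduct F2, which Zn–Cu/NH4Cl in MeOH debrominates to the parent ketone F3; here regiochemistry does not arise. Formylation (HCO2Et, NaH) at the less hindered C4 gives the hydroxymethylene ketone F4. Two rounds of dianion formation (LiN(i-Pr)2, 2 equiv) and MeI methylate C2 to the dimethyl hydroxymethylene ketone F5. Deformylative diazo transfer (TsN3, Et3N) gives the racemic diazo ketone F6, which is resolved on the chiral phase of step 5 and rejoins the route at 12.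

**Step 8.** Facial selectivity in the trapping of the C5 radical may be poor, or the radical may simply be reduced to the alkane. Fallback: from 15, oxymercuration (Hg(OAc)2, THF/H2O), which adds cis-exo to norbornene-type alkenes with Markovnikov orientation, gives the hydroxy mercurial F7; NaBH4/NaOH reduces it to 17.

**Step 17.** The catalyst may also reduce the conjugated C=C bond, or differentiate the alkenyl and methylene flanks poorly, so that enantiomeric purity is low. Fallback: from 29, Luche reduction (NaBH4, CeCl3·7H2O, MeOH) gives the racemic alcohol F8. Lipase-catalysed acetylation (Burkholderia cepacia lipase, vinyl acetate) then resolves it kinetically: by the empirical size rule the S alcohol is acetylated to the acetate F9, and the unreacted R alcohol is 30.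

**Step 23.** The opening may pass through a free C5' cation and lose control: elimination to allylic alcohols, a 1,2-shift to a ketone, or partial attack at C6'. Fallback: from 36, Ti(OiPr)4-mediated opening with benzoic acid is used instead; the titanium alkoxide of the C7' hydroxyl activates the epoxide and delivers the carboxylate to the distal carbon C5' with inversion, giving the 5'-benzoate F10. K2CO3 in MeOH then gives 37.

**Step 29.** The hindered ylide may convert the C25 aldehyde incompletely, and E/Z mixtures at C9 and C11 may not all equilibrate before the polyene degrades on heating. Fallback: from 26, a Mitsunobu reaction with 2-mercaptobenzothiazole gives the sulfide F11, which H2O2 with (NH4)6Mo7O24·4H2O oxidises to the sulfone F12. Julia–Kocienski olefination of 45 with the anion of F12 (NaN(SiMe3)2, THF, −78 °C) gives 47 without a phosphonium salt.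

## Further compounds

F1 | step 7 | 4-bromo-1-{[tert-butyl(dimethyl)silyl]oxymethyl}-2,2,7-trimethyl-8-oxabicyclo[3.2.1]oct-6-en-3-one (bridgeheads as in 10, either C4 epimer) | CC(C)(C)[Si](C)(C)OC[C@]12O[C@H](C(Br)C(=O)C1(C)C)C=C2C
F2 | step 4 | rac-2,4-dibromo-1-{[tert-butyl(dimethyl)silyl]oxymethyl}-7-methyl-8-oxabicyclo[3.2.1]oct-6-en-3-one | CC(C)(C)[Si](C)(C)OCC12OC(C(Br)C(=O)C1Br)C=C2C
F3 | step 4 | rac-1-{[tert-butyl(dimethyl)silyl]oxymethyl}-7-methyl-8-oxabicyclo[3.2.1]oct-6-en-3-one | CC(C)(C)[Si](C)(C)OCC12OC(CC(=O)C1)C=C2C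
F4 | step 4 | rac-4-(hydroxymethylidene) derivative of F3 | CC(C)(C)[Si](C)(C)OCC12OC(C(=CO)C(=O)C1)C=C2C
F5 | step 4 | rac-4-(hydroxymethylidene)-2,2-dimethyl derivative of F3 | CC(C)(C)[Si](C)(C)OCC12OC(C(=CO)C(=O)C1(C)C)C=C2C
F6 | step 4 | rac-4-diazo-1-{[tert-butyl(dimethyl)silyl]oxymethyl}-2,2,7-trimethyl-8-oxabicyclo[3.2.1]oct-6-en-3-one | CC(C)(C)[Si](C)(C)OCC12OC(C(=[N+]=[N-])C(=O)C1(C)C)C=C2C
F7 | step 8 | 6-exo-(acetoxymercurio) derivative of 17 (mercury on carotenoid C4, cis to the 5-exo hydroxyl) | CC(C)(C)[Si](C)(C)OC[C@]12O[C@H]([C@@H](C(=O)OC)C1(C)C)[C@@H]([Hg]OC(C)=O)[C@@]2(C)O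
F8 | step 17 | rac-4-hydroxy-2,6,6-trimethylcyclohex-2-en-1-one | O=C1C(C)(C)CC(O)C=C1C
F9 | step 17 | (1S)-4-oxo-3,5,5-trimethylcyclohex-2-en-1-yl acetate (acetate of the S alcohol) | O=C1C(C)(C)C[C@H](OC(C)=O)C=C1C
F10 | step 23 | 2-O-benzoate of 37 (benzoate on carotenoid C5') | OC[C@]1(O)C(C)(C)C[C@@H](O[Si](c2ccccc2)(c2ccccc2)C(C)(C)C)C[C@]1(C)OC(=O)c1ccccc1
F11 | step 29 | 2-{[(2E,4E)-3-methyl-5-[(1S,2R,4R)-2,6,6-trimethyl-2-(triethylsilyloxy)-7-oxabicyclo[2.2.1]heptan-1-yl]penta-2,4-dienyl]sulfanyl}-1,3-benzothiazole | S(C/C=C(C)/C=C/[C@]12O[C@H](CC1(C)C)C[C@@]2(C)O[Si](CC)(CC)CC)c1nc2ccccc2s1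
F12 | step 29 | sulfone corresponding to F11 | O=S(=O)(C/C=C(C)/C=C/[C@]12O[C@H](CC1(C)C)C[C@@]2(C)O[Si](CC)(CC)CC)c1nc2ccccc2s1
A1 | alternative 1 | ethyl (2E,4E)-5-[(1S,2R,4R)-2-hydroxy-2,6,6-trimethyl-7-oxabicyclo[2.2.1]heptan-1-yl]-3-methylpenta-2,4-dienoate | CCOC(=O)/C=C(C)/C=C/[C@]12O[C@H](CC1(C)C)C[C@@]2(C)O
A2 | alternative 1 | ethyl (2E,4E)-5-(4-hydroxy-2,2,6-trimethyl-7-oxabicyclo[4.1.0]heptan-1-yl)-3-methylpenta-2,4-dienoate, oxirane cis to the hydroxyl (syn epoxide) | CCOC(=O)/C=C(C)/C=C/[C@]12C(C)(C)C[C@@H](O)C[C@@]1(C)O2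
A3 | alternative 2 | trimethyl[(5,8,8-trimethyl-2,3-dioxabicyclo[2.2.2]oct-5-en-1-yl)ethynyl]silane (endoperoxide) | C[Si](C)(C)C#C[C@@]12OO[C@@H](C=C1C)CC2(C)C
A4 | alternative 2 | trimethyl[(2,6,6-trimethylcyclohexa-1,3-dien-1-yl)ethynyl]silane | C[Si](C)(C)C#CC1=C(C)C=CCC1(C)C
A5 | alternative 3 | methyl 1-{[tert-butyl(diphenyl)silyl]oxymethyl}-2,6,6-trimethyl-5-oxo-7-oxabicyclo[2.2.1]heptane-2-carboxylate | CC(C)(C)[Si](c1ccccc1)(c1ccccc1)OC[C@]12O[C@H](C(=O)C1(C)C)C[C@@]2(C)C(=O)OC
A6 | alternative 3 | 5-{[tert-butyl(diphenyl)silyl]oxy}-1-diazo-3,3-dimethylpentane-2,4-dione | [N-]=[N+]=CC(=O)C(C)(C)C(=O)CO[Si](c1ccccc1)(c1ccccc1)C(C)(C)C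
A7 | alternative 3 | methyl methacrylate | C=C(C)C(=O)OC
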